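**Retrosynthetic overview**

1. Atom numbers follow the germacrane skeleton: C1 ketone, C3–O–C10 furanone bridge, C4=C5 olefin, C6 lactone carbinol, C8 ester, C9 hydroxyl, C11=C13 methylene, C12 lactone carbonyl.
2. The ten-membered carbocycle is formed last, by ring-closing metathesis at C4=C5; the bridged bicycle only accommodates the Z olefin.
3. The key C6–C7 bond comes from an intermolecular indium-mediated carbonyl allylation of acrolein by a cyclic allylic bromide (an α-bromomethyl δ-lactone closed through O9). Translactonization then gives the trans α-methylene γ-lactone and frees the C9 hydroxyl.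
4. The δ-lactone bromide comes from ring-closing metathesis of a 2-(bromomethyl)acrylate onto a C7 vinyl group; the C8/C9 syn-diol comes from γ-alkoxyallylboration of a furanone aldehyde.
5. The furanone with the C10 quaternary centre comes from 2-C-methyl-D-ribono-1,4-lactone. Ring order: furanone, temporary δ-lactone, γ-lactone, ten-membered ring.

Assumption: compounds 1, 14, 22 and (+)-Ipc2BOMe are purchased, and compound 5 is written in its open keto form although it equilibrates with the cyclic hemiketal.

**Route**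

Step 1
Reactants: 1 2-C-methyl-D-ribono-1,4-lactone [(3R,4R,5R)-3,4-dihydroxy-5-(hydroxymethyl)-3-methyloxolan-2-one]
Product: 2 (3R,4R,5R)-4-(tert-butyldimethylsilyloxy)-5-[(tert-butyldimethylsilyloxy)methyl]-3-hydroxy-3-methyloxolan-2-one
Conditions: TBSCl (2.5 equiv), imidazole, DMF, 0 → 40 °C
Reagents that add atoms: tert-butyldimethylsilyl chloride CC(C)(C)[Si](C)(C)Cl
Why: Silyl ether formation caps the primary and secondary hydroxyls while the hindered tertiary hydroxyl (the future furanone oxygen at C10) stays free; no stereocentre is touched.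

Step 2
Reactants: 2 the bis-silyl lactone; 3 2-methylbut-1-en-3-yne
Product: 5 (6R,7R,8R)-7,9-bis(tert-butyldimethylsilyloxy)-6,8-dihydroxy-2,6-dimethylnon-1-en-3-yn-5-one, via lithium acetylide 4 (not isolated)
Conditions: 3 (3.2 equiv), n-BuLi (3.0 equiv), THF, −78 °C; then 2, −78 → −20 °C; aq NH4Cl
Reagents that add atoms: none
Why: Acetylide addition to a lactone stops at the ketone oxidation level because the lithium hemiketal alkoxide persists until the quench (one equivalent of base is consumed by the tertiary OH); the stereocentres of 1 are carried over unchanged.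

Step 3
Reactants: 5 the hydroxy ynone
Product: 6 (2R)-2-[(1R,2R)-1,3-bis(tert-butyldimethylsilyloxy)-2-hydroxypropyl]-2-methyl-5-(prop-1-en-2-yl)furan-3(2H)-one
Conditions: AuCl(PPh3) (5 mol %), AgOTf (5 mol %), toluene, rt
Reagents that add atoms: none
Why: Gold-catalysed 5-endo-dig cycloisomerization of the α'-hydroxy ynone by the free tertiary hydroxyl gives the 3(2H)-furanone; the neighbouring secondary oxygen is silylated so no pyranone can form, and C10 keeps the configuration it had in 1.

Step 4
Reactants: 6 the bis-silyl furanone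
Product: 7 (2R)-2-methyl-5-(prop-1-en-2-yl)-2-[(1R,2R)-1,2,3-trihydroxypropyl]furan-3(2H)-one
Conditions: 48% aq HF, MeCN, 0 °C → rt
Reagents that add atoms: none
Why: Acidic fluoride desilylation removes both silyl ethers without exposing the β-hydroxy ketone to base, which would invite retro-aldol cleavage.

Step 5
Reactants: 7 the triol
Product: 8 (2R)-2-methyl-3-oxo-5-(prop-1-en-2-yl)-2,3-dihydrofuran-2-carbaldehyde
Conditions: NaIO4 (2.5 equiv), THF/pH 7 buffer, 0 °C → rt; extract, dry by toluene azeotrope, use crude at once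
Reagents that add atoms: none
Why: Malaprade glycol cleavage of the triol removes two carbons as formic acid and formaldehyde and leaves a non-enolizable quaternary aldehyde, so C10 cannot epimerize.

Step 6
Reactants: 9 4-methoxybenzyl alcohol; 10 allyl bromide
Product: 11 allyl 4-methoxybenzyl ether [1-methoxy-4-[(prop-2-en-1-yloxy)methyl]benzene]
Conditions: NaH, THF/DMF, 0 °C → rt
Reagents that add atoms: none
Why: Williamson ether synthesis of a primary alkoxide with an allylic bromide.

Step 7
Reactants: 8 the furanone aldehyde; 11 allyl 4-methoxybenzyl ether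
Product: 13 (2R)-2-{(1R,2S)-1-hydroxy-2-[(4-methoxyphenyl)methoxy]but-3-en-1-yl}-2-methyl-5-(prop-1-en-2-yl)furan-3(2H)-one, via alkoxyallylborane 12 (not isolated)
Conditions: 11, sec-BuLi, THF, −78 °C; (+)-Ipc2BOMe (the reagent derived from (−)-α-pinene); BF3·OEt2; then 8, −78 °C; aq NaHCO3, 30% H2O2, 0 °C → rt
Reagents that add atoms: none
Why: Brown γ-alkoxyallylboration: the Z-γ-alkoxyallylborane adds through a chair transition state to give the syn 1,2-diol monoether, the (+)-Ipc ligands send the allyl group to the Re face of the aldehyde, and this matches the polar Felkin–Anh preference of the α-oxygenated quaternary centre, so C9 (R) and C8 (S) are set together.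

Step 8
Reactants: 13 the homoallylic alcohol; 14 2-(bromomethyl)acrylic acid
Product: 15 (1R,2S)-2-[(4-methoxyphenyl)methoxy]-1-[(2R)-2-methyl-3-oxo-5-(prop-1-en-2-yl)-2,3-dihydrofuran-2-yl]but-3-en-1-yl 2-(bromomethyl)prop-2-enoate
Conditions: DCC, DMAP (0.1 equiv), CH2Cl2, 0 °C → rt
Reagents that add atoms: none
Why: Steglich esterification acylates the only free hydroxyl (O9) under near-neutral conditions that leave the allylic bromide and the β-hydroxy ketone motif intact.

Step 9
Reactants: 15 the diene ester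
Product: 16 (5S,6R)-3-(bromomethyl)-5-[(4-methoxyphenyl)methoxy]-6-[(2R)-2-methyl-3-oxo-5-(prop-1-en-2-yl)-2,3-dihydrofuran-2-yl]-5,6-dihydro-2H-pyran-2-one
Conditions: second-generation Grubbs catalyst (5 mol %), toluene, 80 °C, 5 mM
Reagents that add atoms: none
Why: Ring-closing metathesis of the C7 vinyl group onto the 2-substituted acrylate gives the six-membered unsaturated lactone and so creates a cyclic allylic bromide; closure onto the isopropenyl group would need a bridgehead olefin in a small bicycle and does not compete.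

Step 10
Reactants: 16 the δ-lactone allylic bromide; 17 acrolein (prop-2-enal)
Product: 19 (4S,5R)-5-ethenyl-4-{(1S,2R)-2-hydroxy-1-[(4-methoxyphenyl)methoxy]-2-[(2R)-2-methyl-3-oxo-5-(prop-1-en-2-yl)-2,3-dihydrofuran-2-yl]ethyl}-3-methylideneoxolan-2-one, via hydroxy δ-lactone 18 (not isolated)
Conditions: indium powder (1.5 equiv), 17 (3 equiv), THF/sat. aq NH4Cl 1:1, rt; extract; then CSA (0.1 equiv), CH2Cl2, rt
Reagents that add atoms: none
Why: Barbier-type indium carbonyl allylation: the ring-locked E-type allylindium reacts at its γ-carbon through a chair transition state (anti adduct) on the ring face opposite the pseudoaxial C8 ether and the C9 side chain, which sets C7 (S) and C6 (R), and the new γ-hydroxyl then translactonizes to the more stable trans γ-lactone, releasing the C9 hydroxyl.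

Step 11
Reactants: 19 the γ-lactone alcohol
Product: 20 (4S,5R)-5-ethenyl-4-{(1S,2R)-1-[(4-methoxyphenyl)methoxy]-2-[(2R)-2-methyl-3-oxo-5-(prop-1-en-2-yl)-2,3-dihydrofuran-2-yl]-2-(triethylsilyloxy)ethyl}-3-methylideneoxolan-2-one
Conditions: TESOTf, 2,6-lutidine, CH2Cl2, −78 → 0 °C
Reagents that add atoms: triethylsilyl trifluoromethanesulfonate CC[Si](CC)(CC)OS(=O)(=O)C(F)(F)F
Why: Silylation with a silyl triflate and a hindered base protects the hindered C9 hydroxyl without base strong enough to trigger retro-aldol cleavage or isomerization of the exocyclic methylene.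

Step 12
Reactants: 20 the silyl ether
Product: 21 (4R,5R)-5-ethenyl-4-{(1S,2R)-1-hydroxy-2-[(2R)-2-methyl-3-oxo-5-(prop-1-en-2-yl)-2,3-dihydrofuran-2-yl]-2-(triethylsilyloxy)ethyl}-3-methylideneoxolan-2-one
Conditions: DDQ, CH2Cl2/pH 7 buffer 10:1, 0 °C → rt
Reagents that add atoms: none
Why: Oxidative cleavage of the p-methoxybenzyl ether under buffered neutral conditions frees only the C8 hydroxyl and spares the silyl ether and the electron-poor olefins (the 4R label reflects a priority change, not an inversion).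

Step 13
Reactants: 21 the C8 alcohol; 22 (R)-2-methylbutanoic acid
Product: 24 (1S,2R)-1-[(4S,5R)-5-ethenyl-3-methylidene-2-oxooxolan-4-yl]-2-[(2R)-2-methyl-3-oxo-5-(prop-1-en-2-yl)-2,3-dihydrofuran-2-yl]-2-(triethylsilyloxy)ethyl (2R)-2-methylbutanoate, via mixed anhydride 23 (not isolated)
Conditions: 22, 2,4,6-trichlorobenzoyl chloride, Et3N, toluene, rt; then 21, DMAP, toluene, 0 °C → rt
Reagents that add atoms: none
Why: Yamaguchi esterification acylates the hindered secondary C8 hydroxyl with the preformed mixed anhydride under mild conditions that keep the α-stereocentre of the acid; the C9 oxygen is blocked so no regiochemical choice arises.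

Step 14
Reactants: 24 the seco diene
Product: 25 (4Z,6R,7S,8S,9R,10R)-8-[(2R)-2-methylbutanoyloxy]-1-oxo-9-(triethylsilyloxy)-3,10-epoxygermacra-2,4,11(13)-trien-12,6-olide
Conditions: second-generation Hoveyda–Grubbs catalyst (20 mol % in portions), toluene, 100 °C, 1 mM
Reagents that add atoms: none
Why: Ring-closing metathesis between the C6 vinyl group and the furanone isopropenyl group forms the C4=C5 trisubstituted olefin and the ten-membered carbocycle; the furanone-bridged ring can only hold the Z olefin.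

Step 15
Reactants: 25 the silyl-protected macrocycle
Product: 26 target CNP0146060.1 [(4Z,6R,7S,8S,9R,10R)-9-hydroxy-8-[(2R)-2-methylbutanoyloxy]-1-oxo-3,10-epoxygermacra-2,4,11(13)-trien-12,6-olide]
Conditions: HF·pyridine, THF/pyridine, 0 °C
Reagents that add atoms: none
Why: Mildly acidic fluoride desilylation frees the C9 hydroxyl without the basic conditions that would cause acyl migration from O8, retro-aldol cleavage or addition to the α-methylene lactone.

**Compound list**

1 | 2-C-methyl-D-ribono-1,4-lactone | O=C1O[C@H](CO)[C@@H](O)[C@@]1(C)O | starting material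
2 | (3R,4R,5R)-4-(tert-butyldimethylsilyloxy)-5-[(tert-butyldimethylsilyloxy)methyl]-3-hydroxy-3-methyloxolan-2-one | O=C1O[C@H](CO[Si](C)(C)C(C)(C)C)[C@@H](O[Si](C)(C)C(C)(C)C)[C@@]1(C)O | intermediate
3 | 2-methylbut-1-en-3-yne | C=C(C)C#C | starting material
4 | lithium 3-methylbut-3-en-1-yn-1-ide | [Li]C#CC(C)=C | intermediate (not isolated)
5 | (6R,7R,8R)-7,9-bis(tert-butyldimethylsilyloxy)-6,8-dihydroxy-2,6-dimethylnon-1-en-3-yn-5-one | C=C(C)C#CC(=O)[C@](C)(O)[C@H](O[Si](C)(C)C(C)(C)C)[C@H](O)CO[Si](C)(C)C(C)(C)C | intermediate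
6 | (2R)-2-[(1R,2R)-1,3-bis(tert-butyldimethylsilyloxy)-2-hydroxypropyl]-2-methyl-5-(prop-1-en-2-yl)furan-3(2H)-one | C=C(C)C1=CC(=O)[C@](C)(O1)[C@H](O[Si](C)(C)C(C)(C)C)[C@H](O)CO[Si](C)(C)C(C)(C)C | intermediate
7 | (2R)-2-methyl-5-(prop-1-en-2-yl)-2-[(1R,2R)-1,2,3-trihydroxypropyl]furan-3(2H)-one | C=C(C)C1=CC(=O)[C@](C)(O1)[C@H](O)[C@H](O)CO | intermediate
8 | (2R)-2-methyl-3-oxo-5-(prop-1-en-2-yl)-2,3-dihydrofuran-2-carbaldehyde | C=C(C)C1=CC(=O)[C@](C)(O1)C=O | intermediate
9 | 4-methoxybenzyl alcohol | COc1ccc(CO)cc1 | starting material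
10 | allyl bromide | C=CCBr | starting material
11 | allyl 4-methoxybenzyl ether | C=CCOCc1ccc(OC)cc1 | intermediate
12 | [(Z)-3-(4-methoxybenzyloxy)prop-2-en-1-yl]bis(isopinocampheyl)borane | COc1ccc(CO/C=C\CB([C@H]2C[C@H]3C[C@@H]([C@@H]2C)C3(C)C)[C@H]2C[C@H]3C[C@@H]([C@@H]2C)C3(C)C)cc1 | intermediate (not isolated)
13 | (2R)-2-{(1R,2S)-1-hydroxy-2-[(4-methoxyphenyl)methoxy]but-3-en-1-yl}-2-methyl-5-(prop-1-en-2-yl)furan-3(2H)-one | C=C(C)C1=CC(=O)[C@](C)(O1)[C@H](O)[C@@H](OCc2ccc(OC)cc2)C=C | intermediate
14 | 2-(bromomethyl)acrylic acid | C=C(CBr)C(=O)O | starting material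
15 | (1R,2S)-2-[(4-methoxyphenyl)methoxy]-1-[(2R)-2-methyl-3-oxo-5-(prop-1-en-2-yl)-2,3-dihydrofuran-2-yl]but-3-en-1-yl 2-(bromomethyl)prop-2-enoate | C=C(C)C1=CC(=O)[C@](C)(O1)[C@H](OC(=O)C(=C)CBr)[C@@H](OCc2ccc(OC)cc2)C=C | intermediate
16 | (5S,6R)-3-(bromomethyl)-5-[(4-methoxyphenyl)methoxy]-6-[(2R)-2-methyl-3-oxo-5-(prop-1-en-2-yl)-2,3-dihydrofuran-2-yl]-5,6-dihydro-2H-pyran-2-one | C=C(C)C1=CC(=O)[C@](C)(O1)[C@@H]2OC(=O)C(CBr)=C[C@@H]2OCc3ccc(OC)cc3 | intermediate
17 | acrolein | C=CC=O | starting material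
18 | (4S,5S,6R)-4-[(1R)-1-hydroxyprop-2-en-1-yl]-5-[(4-methoxyphenyl)methoxy]-6-[(2R)-2-methyl-3-oxo-5-(prop-1-en-2-yl)-2,3-dihydrofuran-2-yl]-3-methylideneoxan-2-one | C=C(C)C1=CC(=O)[C@](C)(O1)[C@@H]2OC(=O)C(=C)[C@@H]([C@H](O)C=C)[C@@H]2OCc3ccc(OC)cc3 | intermediate (not isolated)
19 | (4S,5R)-5-ethenyl-4-{(1S,2R)-2-hydroxy-1-[(4-methoxyphenyl)methoxy]-2-[(2R)-2-methyl-3-oxo-5-(prop-1-en-2-yl)-2,3-dihydrofuran-2-yl]ethyl}-3-methylideneoxolan-2-one | C=C1C(=O)O[C@H](C=C)[C@H]1[C@H](OCc2ccc(OC)cc2)[C@@H](O)[C@@]3(C)OC(=CC3=O)C(C)=C | intermediate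
20 | 9-O-triethylsilyl ether of 19 | C=C1C(=O)O[C@H](C=C)[C@H]1[C@H](OCc2ccc(OC)cc2)[C@@H](O[Si](CC)(CC)CC)[C@@]3(C)OC(=CC3=O)C(C)=C | intermediate
21 | (4R,5R)-5-ethenyl-4-{(1S,2R)-1-hydroxy-2-[(2R)-2-methyl-3-oxo-5-(prop-1-en-2-yl)-2,3-dihydrofuran-2-yl]-2-(triethylsilyloxy)ethyl}-3-methylideneoxolan-2-one | C=C1C(=O)O[C@H](C=C)[C@H]1[C@H](O)[C@@H](O[Si](CC)(CC)CC)[C@@]2(C)OC(=CC2=O)C(C)=C | intermediate
22 | (R)-2-methylbutanoic acid | CC[C@@H](C)C(=O)O | starting material
23 | (2R)-2-methylbutanoic 2,4,6-trichlorobenzoic anhydride | CC[C@@H](C)C(=O)OC(=O)c1c(Cl)cc(Cl)cc1Cl | intermediate (not isolated)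
24 | (1S,2R)-1-[(4S,5R)-5-ethenyl-3-methylidene-2-oxooxolan-4-yl]-2-[(2R)-2-methyl-3-oxo-5-(prop-1-en-2-yl)-2,3-dihydrofuran-2-yl]-2-(triethylsilyloxy)ethyl (2R)-2-methylbutanoate | C=C1C(=O)O[C@H](C=C)[C@H]1[C@H](OC(=O)[C@H](C)CC)[C@@H](O[Si](CC)(CC)CC)[C@@]2(C)OC(=CC2=O)C(C)=C | intermediate
25 | 9-O-triethylsilyl ether of the target | C=C1C(=O)O[C@@H]2/C=C(/C)C3=CC(=O)[C@](C)(O3)[C@H](O[Si](CC)(CC)CC)[C@@H](OC(=O)[C@H](C)CC)[C@@H]12 | intermediate
26 | CNP0146060.1 | C=C1C(=O)O[C@@H]2/C=C(/C)C3=CC(=O)[C@](C)(O3)[C@H](O)[C@@H](OC(=O)[C@H](C)CC)[C@@H]12 | target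

**Count**

Total steps: 15. Longest linear sequence: 14 steps (1 to 26 through steps 1–5 and 7–15; step 6 is a one-step side branch).

**Three steps most likely to fail, each with a fallback**

Step 14, the macrocyclic ring-closing metathesis. The ring is strained and one partner is a conjugated 1,1-disubstituted olefin, so the reaction may stall or give C5 homodimers. The fallback changes the order of bond construction. It sets out from 21 and closes the ring before the acyl group is introduced, which removes the bulky acyloxy group from the chain that has to fold. This gives the macrocyclic alcohol F1. F1 is then acylated with 22 through mixed anhydride 23 under the conditions of step 13, and the route is rejoined at 25.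

Step 10, the indium allylation. The allylindium carries an ether at the carbon next to its reacting terminus, so it may lose that ether by vinylogous β-elimination to a pyranone, or simply be protonated in the aqueous medium. The fallback replaces the allylmetal by an allylboron reagent, which has no carbanion character. It sets out from 16, which is borylated with B2pin2 and Pd2(dba)3 in toluene/DMSO at 50 °C to give the allylboronate F2. F2 adds to acrolein 17 on warming in toluene, or at room temperature with catalytic Sc(OTf)3, through the same chair transition state and with the same facial bias. Hydrolytic work-up gives 18, and CSA converts 18 into 19, where the route is rejoined.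

Step 7, the alkoxyallylboration. Aldehyde 8 is a non-enolizable β-keto aldehyde that hydrates and can deformylate, and the metalation of 11 in the flask may be incomplete or accompanied by Wittig rearrangement. The fallback moves from reagent control to substrate control with an isolable nucleophile. It sets out from 11, which is lithiated with sec-BuLi at −78 °C and quenched with Bu3SnCl to give the purified allylstannane F3. F3 is added to 8 with BF3·OEt2 in CH2Cl2 at −78 °C. The open antiperiplanar transition state gives the syn adduct, and polar Felkin–Anh control at the quaternary α-centre gives the 9R configuration. No oxidative work-up is needed, and the route is rejoined at 13.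

**Further compounds**

F1 | step 14 | 8-hydroxy macrocycle (25 without the 2-methylbutanoyl group; 9-O-triethylsilyl) | C=C1C(=O)O[C@@H]2/C=C(/C)C3=CC(=O)[C@](C)(O3)[C@H](O[Si](CC)(CC)CC)[C@@H](O)[C@@H]12
F2 | step 10 | (5S,6R)-5-[(4-methoxyphenyl)methoxy]-6-[(2R)-2-methyl-3-oxo-5-(prop-1-en-2-yl)-2,3-dihydrofuran-2-yl]-3-[(4,4,5,5-tetramethyl-1,3,2-dioxaborolan-2-yl)methyl]-5,6-dihydro-2H-pyran-2-one | C=C(C)C1=CC(=O)[C@](C)(O1)[C@@H]2OC(=O)C(CB3OC(C)(C)C(C)(C)O3)=C[C@@H]2OCc3ccc(OC)cc3
F3 | step 7 | (Z)-tributyl{3-[(4-methoxyphenyl)methoxy]prop-2-en-1-yl}stannane | CCCC[Sn](CCCC)(CCCC)C/C=C\OCc1ccc(OC)cc1
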